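**Retrosynthetic overview**

1. The quinone is carried as a 1,4-dimethoxybenzene and unmasked last by oxidative demethylation; the benzene ring is bought, not made.
2. The gem-dimethyl carbon C6 of the 2,6,6-trimethylcyclohex-2-ene ring is traced back to C(CH3)(CHO): one methyl is carried as a formyl activating group and later reduced through its tosylhydrazone.
3. Key disconnection: retro-[4+2] across ring bonds C1–C6 and C4–C5 gives methacrolein and an acyclic, achiral aryl tetraene ending in an (E)-1-alkyl-2-methylbuta-1,3-diene; the union is made at the most hindered bond, between the stereogenic C1 and the fully substituted C6.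
4. Enabling feature: ring atoms C1(H)–C2(CH3)=C3(H)–C4(H2) are a butadiene retron with the double bond exactly where a [4+2] leaves it, C5(H2)–C6(CH3)2 is an isobutene unit whose fully substituted carbon tolerates a formyl group, and C1 is the only stereocentre.
5. Ring order: the cyclohexene is the only ring formed and the last one closed; the tetraene comes from (2E,6E)-farnesyl bromide and lithiated 1,4-dimethoxybenzene by terminal allylic oxidation and methylenation.

Key step: step 5

Assumption: the sense of induction is taken from the formyl C–H···O binding model for 2-substituted acroleins on N-protonated oxazaborolidines, by which the (3aR)-catalyst leaves the Si face of the enal α-carbon open; should the first assay show the opposite sense, the mirror-image catalyst is used with no other change.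

**Route**

Step 1
Reactants: 1 1,4-dimethoxybenzene; 2 (2E,6E)-farnesyl bromide
Product: 4 1,4-dimethoxy-2-[(2E,6E)-3,7,11-trimethyldodeca-2,6,10-trien-1-yl]benzene, via (2,5-dimethoxyphenyl)lithium 3 (not isolated)
Conditions: n-BuLi, TMEDA, THF, 0 °C; then CuBr·SMe2 (10 mol%), 2, −78 °C → rt
Reagents that add atoms: none
Why: Directed ortho-lithiation followed by copper-assisted SN2 allylation of the aryl nucleophile with the primary allylic bromide is standard arene prenylation and should leave the (E)-alkenes untouched; no stereocentre is formed.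

Step 2
Reactants: 4 1,4-dimethoxy-2-[(2E,6E)-3,7,11-trimethyldodeca-2,6,10-trien-1-yl]benzene
Product: 5 (2E,6E,10E)-12-(2,5-dimethoxyphenyl)-2,6,10-trimethyldodeca-2,6,10-trien-1-ol
Conditions: SeO2 (0.3 equiv), t-BuOOH (70% aq.), salicylic acid (10 mol%), CH2Cl2, 0 °C → rt, stopped at partial conversion, 4 recycled
Reagents that add atoms: tert-butyl hydroperoxide CC(C)(C)OO (oxygen, relayed through catalytic SeO2, O=[Se]=O)
Why: Riley allylic oxidation (ene reaction of SeO2, then [2,3]-sigmatropic shift) should attack the most electron-rich and least hindered terminal isopropylidene at its (E)-methyl group and give the (E)-allylic alcohol; no stereocentre is formed.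

Step 3
Reactants: 5 (2E,6E,10E)-12-(2,5-dimethoxyphenyl)-2,6,10-trimethyldodeca-2,6,10-trien-1-ol
Product: 6 (2E,6E,10E)-12-(2,5-dimethoxyphenyl)-2,6,10-trimethyldodeca-2,6,10-trienal
Conditions: MnO2 (activated, excess), CH2Cl2, rt
Reagents that add atoms: none
Why: MnO2 oxidation is selective for the allylic alcohol and should give the conjugated (E)-enal without touching the isolated alkenes or the arene.

Step 4
Reactants: 6 (2E,6E,10E)-12-(2,5-dimethoxyphenyl)-2,6,10-trimethyldodeca-2,6,10-trienal
Product: 7 1,4-dimethoxy-2-[(2E,6E,10E)-3,7,11-trimethyltrideca-2,6,10,12-tetraen-1-yl]benzene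
Conditions: Ph3PCH3Br, KN(SiMe3)2, THF, 0 °C; then 6, −78 → 0 °C
Reagents that add atoms: methyltriphenylphosphonium bromide C[P+](c1ccccc1)(c1ccccc1)c1ccccc1.[Br-]
Why: Wittig methylenation by the non-stabilised ylide proceeds by 1,2-addition to the enal and keeps the (E)-trisubstituted alkene, so the (E)-1-alkyl-2-methylbutadiene terminus is delivered with the chain in the outside position.

Step 5
Reactants: 7 1,4-dimethoxy-2-[(2E,6E,10E)-3,7,11-trimethyltrideca-2,6,10,12-tetraen-1-yl]benzene; 8 methacrolein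
Product: 9 (1R,2S)-2-[(3E,7E)-9-(2,5-dimethoxyphenyl)-3,7-dimethylnona-3,7-dien-1-yl]-1,3-dimethylcyclohex-3-ene-1-carbaldehyde
Conditions: 8 (4 equiv), (3aR)-1-(2-methylphenyl)-3,3-diphenyltetrahydro-1H,3H-pyrrolo[1,2-c][1,3,2]oxazaborole (20 mol%), HN(SO2CF3)2 (17 mol%), CH2Cl2, −78 → −40 °C; then Et3N
Reagents that add atoms: none
Why: The reaction is a concerted, asynchronous Diels–Alder [4+2] cycloaddition between the s-cis (E)-diene terminus of 7 and methacrolein bound through its carbonyl oxygen to the boron of the N-protonated oxazaborolidine; the closest known reaction type is the oxazaborolidinium-catalysed enantioselective Diels–Alder reaction of 2-substituted acroleins with acyclic alkyl dienes. The cyclohexene is closed by intermolecular [4+2] annulation, which forms the bond between the chain-bearing CH (C2 of 9) and the formyl-bearing quaternary carbon (C1 of 9) together with the CH2–CH2 bond, and leaves the ring double bond in its final place. The CH stereocentre is controlled by the catalyst, whose aryl group shields one face of the bound s-trans enal so that the diene adds to the Si face of the α-carbon, combined with the endo position of the formyl group; the quaternary stereocentre is set at the same time and loses its stereogenicity in step 7. The step needs the orientation in which the formyl-bearing carbon bonds to the substituted diene terminus, and this is secured because the enal β-carbon bonds first to the unhindered CH2 terminus, the 1-alkyl group outweighing the 2-methyl group. It needs endo selectivity, which the (E)-diene favours because its inside substituent is H and the α-methyl group takes the exo position; any exo adduct is a diastereomer of 9 and is removed by chromatography before it could appear as the wrong enantiomer after step 7. It needs chemoselectivity for the conjugated diene, and the isolated trisubstituted alkenes and the arene should stay spectators at low temperature because the acid is used in deficit and is fully bound in the catalyst.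

Step 6
Reactants: 9 (1R,2S)-2-[(3E,7E)-9-(2,5-dimethoxyphenyl)-3,7-dimethylnona-3,7-dien-1-yl]-1,3-dimethylcyclohex-3-ene-1-carbaldehyde
Product: 10 N'-[(E)-{(1R,2S)-2-[(3E,7E)-9-(2,5-dimethoxyphenyl)-3,7-dimethylnona-3,7-dien-1-yl]-1,3-dimethylcyclohex-3-en-1-yl}methylidene]-4-methylbenzenesulfonohydrazide
Conditions: TsNHNH2, EtOH, rt → 40 °C
Reagents that add atoms: 4-methylbenzenesulfonohydrazide Cc1ccc(cc1)S(=O)(=O)NN
Why: Hydrazone condensation of the formyl group occurs under near-neutral conditions, and the quaternary α-carbon cannot enolise, so the adjacent CH stereocentre is safe.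

Step 7
Reactants: 10 N'-[(E)-{(1R,2S)-2-[(3E,7E)-9-(2,5-dimethoxyphenyl)-3,7-dimethylnona-3,7-dien-1-yl]-1,3-dimethylcyclohex-3-en-1-yl}methylidene]-4-methylbenzenesulfonohydrazide
Product: 13 2-[(2E,6E)-3,7-dimethyl-9-[(1R)-2,6,6-trimethylcyclohex-2-en-1-yl]nona-2,6-dien-1-yl]-1,4-dimethoxybenzene, via N-boryl tosylhydrazine 11 (not isolated), via alkyldiazene 12 (not isolated)
Conditions: catecholborane, CHCl3, 0 °C → rt; then NaOAc·3H2O, reflux
Reagents that add atoms: none
Why: Caglioti-type tosylhydrazone reduction (hydride addition of catecholborane to C=N, acetate-induced loss of sulfinate to the alkyldiazene, extrusion of N2) turns CH=N into CH3 without strong base or acid, so the benzylic/allylic positions and skipped alkenes should not isomerise; the CH centre keeps its spatial arrangement and is (1R) in 13 only because the CIP priorities change once the former quaternary stereocentre has become the gem-dimethyl carbon.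

Step 8
Reactants: 13 2-[(2E,6E)-3,7-dimethyl-9-[(1R)-2,6,6-trimethylcyclohex-2-en-1-yl]nona-2,6-dien-1-yl]-1,4-dimethoxybenzene
Product: 14 2-[(2E,6E)-3,7-dimethyl-9-[(1R)-2,6,6-trimethylcyclohex-2-en-1-yl]nona-2,6-dien-1-yl]cyclohexa-2,5-diene-1,4-dione
Conditions: (NH4)2Ce(NO3)6, MeCN/H2O (2:1), 0 °C
Reagents that add atoms: water O
Why: Oxidative demethylation by (NH4)2Ce(NO3)6 proceeds through the arene radical cation, which forms far more easily than any oxidation product of the isolated trisubstituted alkenes, and water delivers the quinone oxygens; the remote stereocentre is not affected.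

**Compound list**

1 | 1,4-dimethoxybenzene | COc1ccc(OC)cc1 | starting material
2 | (2E,6E)-farnesyl bromide [(2E,6E)-1-bromo-3,7,11-trimethyldodeca-2,6,10-triene] | CC(C)=CCC/C(C)=C/CC/C(C)=C/CBr | starting material
3 | (2,5-dimethoxyphenyl)lithium | [Li]c1cc(OC)ccc1OC | intermediate (not isolated)
4 | 1,4-dimethoxy-2-[(2E,6E)-3,7,11-trimethyldodeca-2,6,10-trien-1-yl]benzene | CC(C)=CCC/C(C)=C/CC/C(C)=C/Cc1cc(OC)ccc1OC | intermediate
5 | (2E,6E,10E)-12-(2,5-dimethoxyphenyl)-2,6,10-trimethyldodeca-2,6,10-trien-1-ol | OC/C(C)=C/CC/C(C)=C/CC/C(C)=C/Cc1cc(OC)ccc1OC | intermediate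
6 | (2E,6E,10E)-12-(2,5-dimethoxyphenyl)-2,6,10-trimethyldodeca-2,6,10-trienal | O=C/C(C)=C/CC/C(C)=C/CC/C(C)=C/Cc1cc(OC)ccc1OC | intermediate
7 | 1,4-dimethoxy-2-[(2E,6E,10E)-3,7,11-trimethyltrideca-2,6,10,12-tetraen-1-yl]benzene | C=C/C(C)=C/CC/C(C)=C/CC/C(C)=C/Cc1cc(OC)ccc1OC | intermediate
8 | methacrolein (2-methylprop-2-enal) | CC(=C)C=O | starting material
9 | (1R,2S)-2-[(3E,7E)-9-(2,5-dimethoxyphenyl)-3,7-dimethylnona-3,7-dien-1-yl]-1,3-dimethylcyclohex-3-ene-1-carbaldehyde (formyl cis to the chain) | CC1=CCC[C@@](C)(C=O)[C@H]1CC/C(C)=C/CC/C(C)=C/Cc1cc(OC)ccc1OC | intermediate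
10 | N'-[(E)-{(1R,2S)-2-[(3E,7E)-9-(2,5-dimethoxyphenyl)-3,7-dimethylnona-3,7-dien-1-yl]-1,3-dimethylcyclohex-3-en-1-yl}methylidene]-4-methylbenzenesulfonohydrazide | CC1=CCC[C@@](C)(/C=N/NS(=O)(=O)c2ccc(C)cc2)[C@H]1CC/C(C)=C/CC/C(C)=C/Cc1cc(OC)ccc1OC | intermediate
11 | N-(1,3,2-benzodioxaborol-2-yl)-N-{[(1R,2S)-2-[(3E,7E)-9-(2,5-dimethoxyphenyl)-3,7-dimethylnona-3,7-dien-1-yl]-1,3-dimethylcyclohex-3-en-1-yl]methyl}-N'-(4-methylbenzenesulfonyl)hydrazine | CC1=CCC[C@@](C)(CN(B2Oc3ccccc3O2)NS(=O)(=O)c2ccc(C)cc2)[C@H]1CC/C(C)=C/CC/C(C)=C/Cc1cc(OC)ccc1OC | intermediate (not isolated)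
12 | {[(1R,2S)-2-[(3E,7E)-9-(2,5-dimethoxyphenyl)-3,7-dimethylnona-3,7-dien-1-yl]-1,3-dimethylcyclohex-3-en-1-yl]methyl}diazene | CC1=CCC[C@@](C)(CN=N)[C@H]1CC/C(C)=C/CC/C(C)=C/Cc1cc(OC)ccc1OC | intermediate (not isolated)
13 | 2-[(2E,6E)-3,7-dimethyl-9-[(1R)-2,6,6-trimethylcyclohex-2-en-1-yl]nona-2,6-dien-1-yl]-1,4-dimethoxybenzene | CC1=CCCC(C)(C)[C@H]1CC/C(C)=C/CC/C(C)=C/Cc1cc(OC)ccc1OC | intermediate
14 | 2-[(2E,6E)-3,7-dimethyl-9-[(1R)-2,6,6-trimethylcyclohex-2-en-1-yl]nona-2,6-dien-1-yl]cyclohexa-2,5-diene-1,4-dione | CC1=CCCC(C)(C)[C@H]1CC/C(C)=C/CC/C(C)=C/CC1=CC(=O)C=CC1=O | target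

**Summary**

Total step count: 8. Longest linear sequence: 8 steps (1 or 2 to 14).

Steps most likely to fail:

Step 5. The cycloaddition may leak into the other regiochemical mode (formyl-bearing carbon bonding to the unsubstituted diene terminus), exo approach or weak facial shielding may erode stereochemical purity, and the acidic catalyst may trigger cationic cyclisation of the polyene. The fallback abandons the cycloaddition and takes the ring preformed; it sets out from 3 and returns at 13. Aryllithium 3 is allylated with commercial geranyl bromide under the conditions of step 1 to give 2-[(2E)-3,7-dimethylocta-2,6-dien-1-yl]-1,4-dimethoxybenzene F1. Riley oxidation (SeO2, t-BuOOH) gives (2E,6E)-8-(2,5-dimethoxyphenyl)-2,6-dimethylocta-2,6-dien-1-ol F2, and PBr3 in Et2O at 0 °C gives 2-[(2E,6E)-8-bromo-3,7-dimethylocta-2,6-dien-1-yl]-1,4-dimethoxybenzene F3. Separately, commercial racemic α-cyclogeranic acid is resolved by crystallisation of its salt with enantiopure 1-phenylethylamine to give (1R)-2,6,6-trimethylcyclohex-2-ene-1-carboxylic acid F4. LiAlH4 reduces F4 to [(1R)-2,6,6-trimethylcyclohex-2-en-1-yl]methanol F5, PhSSPh/PBu3 converts it into ({[(1R)-2,6,6-trimethylcyclohex-2-en-1-yl]methyl}sulfanyl)benzene F6, and H2O2 with catalytic (NH4)6Mo7O24 oxidises this to ({[(1R)-2,6,6-trimethylcyclohex-2-en-1-yl]methyl}sulfonyl)benzene F7. Deprotonation of F7 (n-BuLi, THF, −78 °C) and alkylation with F3 should give 2-[(2E,6E)-9-(benzenesulfonyl)-3,7-dimethyl-9-[(1R)-2,6,6-trimethylcyclohex-2-en-1-yl]nona-2,6-dien-1-yl]-1,4-dimethoxybenzene F8 as both epimers at the sulfonyl carbon. Reductive desulfonylation with Na/Hg amalgam and Na2HPO4 in MeOH then gives 13, which is carried through step 8.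

Step 2. Site selectivity between the terminal and the internal allylic positions may be lost, and over-oxidation or low conversion may occur. The fallback replaces allylic oxidation by cleavage and re-olefination of the terminal alkene; it sets out from 4 and returns at 6. N-Bromosuccinimide in THF/H2O at 0 °C should convert the terminal alkene of 4 into (6E,10E)-3-bromo-12-(2,5-dimethoxyphenyl)-2,6,10-trimethyldodeca-6,10-dien-2-ol F9. K2CO3 in MeOH closes it to 2-[(2E,6E)-9-(3,3-dimethyloxiran-2-yl)-3,7-dimethylnona-2,6-dien-1-yl]-1,4-dimethoxybenzene F10, and H5IO6 in THF/Et2O cleaves this to (4E,8E)-10-(2,5-dimethoxyphenyl)-4,8-dimethyldeca-4,8-dienal F11. Wittig reaction of F11 with the stabilised ylide 2-(triphenylphosphoranylidene)propanal in toluene at 90 °C should give the (E)-enal 6 directly.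

Step 7. Hydride delivery to the hindered neopentyl C=N may be slow, and hydroboration of the alkenes may compete. The fallback removes the oxygen by hydride displacement instead of through a diazene; it sets out from 9 and returns at 13. NaBH4 in MeOH reduces 9 to [(1R,2S)-2-[(3E,7E)-9-(2,5-dimethoxyphenyl)-3,7-dimethylnona-3,7-dien-1-yl]-1,3-dimethylcyclohex-3-en-1-yl]methanol F12. CH3SO2Cl/Et3N gives [(1R,2S)-2-[(3E,7E)-9-(2,5-dimethoxyphenyl)-3,7-dimethylnona-3,7-dien-1-yl]-1,3-dimethylcyclohex-3-en-1-yl]methyl methanesulfonate F13, and LiBHEt3 in THF at reflux should displace the sulfonate to give 13.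

**Further compounds**

F1 | step 5 | 2-[(2E)-3,7-dimethylocta-2,6-dien-1-yl]-1,4-dimethoxybenzene | CC(C)=CCC/C(C)=C/Cc1cc(OC)ccc1OC
F2 | step 5 | (2E,6E)-8-(2,5-dimethoxyphenyl)-2,6-dimethylocta-2,6-dien-1-ol | OC/C(C)=C/CC/C(C)=C/Cc1cc(OC)ccc1OC
F3 | step 5 | 2-[(2E,6E)-8-bromo-3,7-dimethylocta-2,6-dien-1-yl]-1,4-dimethoxybenzene | BrC/C(C)=C/CC/C(C)=C/Cc1cc(OC)ccc1OC
F4 | step 5 | (1R)-2,6,6-trimethylcyclohex-2-ene-1-carboxylic acid | CC1=CCCC(C)(C)[C@H]1C(=O)O
F5 | step 5 | [(1R)-2,6,6-trimethylcyclohex-2-en-1-yl]methanol | CC1=CCCC(C)(C)[C@H]1CO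
F6 | step 5 | ({[(1R)-2,6,6-trimethylcyclohex-2-en-1-yl]methyl}sulfanyl)benzene | CC1=CCCC(C)(C)[C@H]1CSc1ccccc1
F7 | step 5 | ({[(1R)-2,6,6-trimethylcyclohex-2-en-1-yl]methyl}sulfonyl)benzene | CC1=CCCC(C)(C)[C@H]1CS(=O)(=O)c1ccccc1
F8 | step 5 | 2-[(2E,6E)-9-(benzenesulfonyl)-3,7-dimethyl-9-[(1R)-2,6,6-trimethylcyclohex-2-en-1-yl]nona-2,6-dien-1-yl]-1,4-dimethoxybenzene (both epimers at the sulfonyl carbon) | CC1=CCCC(C)(C)[C@H]1C(C/C(C)=C/CC/C(C)=C/Cc1cc(OC)ccc1OC)S(=O)(=O)c1ccccc1
F9 | step 2 | (6E,10E)-3-bromo-12-(2,5-dimethoxyphenyl)-2,6,10-trimethyldodeca-6,10-dien-2-ol (racemic) | CC(C)(O)C(Br)CC/C(C)=C/CC/C(C)=C/Cc1cc(OC)ccc1OC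
F10 | step 2 | 2-[(2E,6E)-9-(3,3-dimethyloxiran-2-yl)-3,7-dimethylnona-2,6-dien-1-yl]-1,4-dimethoxybenzene (racemic) | CC1(C)OC1CC/C(C)=C/CC/C(C)=C/Cc1cc(OC)ccc1OC
F11 | step 2 | (4E,8E)-10-(2,5-dimethoxyphenyl)-4,8-dimethyldeca-4,8-dienal | O=CCC/C(C)=C/CC/C(C)=C/Cc1cc(OC)ccc1OC
F12 | step 7 | [(1R,2S)-2-[(3E,7E)-9-(2,5-dimethoxyphenyl)-3,7-dimethylnona-3,7-dien-1-yl]-1,3-dimethylcyclohex-3-en-1-yl]methanol | CC1=CCC[C@@](C)(CO)[C@H]1CC/C(C)=C/CC/C(C)=C/Cc1cc(OC)ccc1OC
F13 | step 7 | [(1R,2S)-2-[(3E,7E)-9-(2,5-dimethoxyphenyl)-3,7-dimethylnona-3,7-dien-1-yl]-1,3-dimethylcyclohex-3-en-1-yl]methyl methanesulfonate | CC1=CCC[C@@](C)(COS(C)(=O)=O)[C@H]1CC/C(C)=C/CC/C(C)=C/Cc1cc(OC)ccc1OC
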